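**The count.** I began with the easy step of counting reagent per substrate, since a bis adduct carries two reagents on one substrate.

| flask | substrate | reagent | remark | time |
|---|---|---|---|---|
| alpha | 0.029 M | 0.090 M (in portions, 2) | run made earlier; portions every 5.0 min |  |
| beta | 0.11 M | 0.090 M (in portions, 2) | run made earlier; portions every 5.0 min |  |
| delta | 0.39 M | 0.090 M (in portions, 2) | run made earlier; portions every 5.0 min |  |
| south-west | 0.025 M | 0.0900 M (in portions, 2) | the portions of reagent follow each other after 5.0 min, the first at the start | 10 h |
| south | 0.050 M | 0.0900 M (in portions, 2) | the portions of reagent follow each other after 5.0 min, the first at the start | 10 h |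
| north-west | 0.10 M | 0.0900 M (in portions, 2) | the portions of reagent follow each other after 5.0 min, the first at the start | 10 h |
| north | 0.20 M | 0.0900 M (in portions, 2) | the portions of reagent follow each other after 5.0 min, the first at the start | 10 h |
| west | 0.40 M | 0.0900 M (in portions, 2) | the portions of reagent follow each other after 5.0 min, the first at the start | 10 h |

| run | time / h | bis adduct / % | substrate / % |
|---|---|---|---|
| alpha | 0.417 | 10 | 40 |
| alpha | 1.33 | 21 | 9 |
| alpha | 2.50 | 17 | 2 |
| alpha | 4.00 | 16 | 4 |
| alpha | 5.00 | 13 | 0 |
| beta | 0.417 | 2 | 56 |
| beta | 1.33 | 8 | 41 |
| beta | 2.50 | 10 | 40 |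
| beta | 4.00 | 8 | 39 |
| beta | 5.00 | 6 | 33 |
| delta | 1.00 | 0 | 80 |
| delta | 2.00 | 0 | 78 |
| delta | 3.00 | 1 | 79 |
| delta | 4.00 | 0 | 79 |
| delta | 5.00 | 0 | 80 |

(each reading ± 1.5 percentage points)

- a reading or a percentage of bis adduct counts all its forms, free or not
- the concentration of bis adduct that is asked is that of its free form alone
- "hardly changes" means that all values lie within two and a half points (for a concentration: within two and a half percent of the largest)

- [bis adduct] (only what is free in solution) at the end for south-west, south, north-west, north, west, in this order
- how the row runs (hardly changes / rises, then falls / rises all the way / falls, then rises / falls all the way)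

**The balance.** I wrote the reagent balance in fractions of the substrate charge. I called ε the reagent charged per substrate charged, which in north was 0.450. Once the reagent is used up, ε equals the fraction of substrate reacted plus the second additions, so ε minus the reacted fraction is the room for bis adduct.

**The readings.** Delta had ε of 0.231, below one, which made the reagent the limiting reagent. If its reagent was used up, the reading of 80% substrate at 5.00 h left room of 0.0308, within the scatter of the readings, and bis adduct read 0%. Beta, with ε of 0.818, read 33% substrate at 5.00 h, which on the same assumption left room of 0.148, and bis adduct read 6%.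

**One number?** It was not enough, because alpha kept its ε of 3.10 while bis adduct read 21% at 1.33 h and less at 5.00 h, 13%. So ε gave the room and not the clock. The row runs through ε of 3.60, 1.80, 0.900, 0.450 and 0.225. Beta's ε of 0.818 stood beside north-west's 0.900, so I took beta's last reading, made at 5.00 h, as my rough fraction and reckoned 0.00600 M for north-west, in a row that rises, then falls.

**The forecast.** It gave 0.0015 M, 0.0025 M, 0.0033 M, 0.0013 M and 3.000 × 10⁻⁴ M, and rises, then falls, holding bis adduct “limited by substrate at low loading and by selectivity at high loading”. For north-west this stood below my figure.

**The flask.** The row came out 0.00114 M, 0.00971 M, 0.00907 M, 0.00579 M and 0.00324 M, so rises, then falls, the forecast's shape, but south stood at 0.00971 M against its 0.0025 M. The row turned at 0.063 M of substrate, which is ε of 1.42.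

    substrate + reagent → first product (k = 0.504 L mol⁻¹ min⁻¹)
    reagent + first product → bis adduct (k = 0.320 L mol⁻¹ min⁻¹)
    reagent + bis adduct → triple product (k = 0.400 L mol⁻¹ min⁻¹)
    crystals ⇌ bis adduct, rate k4*(cs4 - [bis adduct]) while solid is left; crystals form when [bis adduct] > cs4 (solubility = 0.0750 M, k = 0.121 min⁻¹)
    bis adduct ⇌ isomer of the product (K = 0.790, k = 0.0184 min⁻¹)

**The balance again.** In north, with the reagent at 0% of its charge, ε of 0.450 less the 39 percentage points of substrate reacted left 0.0643 for second additions, and at 10.0 h bis adduct, isomer of the product and triple product, the last counted twice, held 0.0643.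

The readings were generated by integration on assumed constants, and the scatter is random.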